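A leftover opens the case: at 4.00 d the cedar run has 87.6% of its solid substrate outside the side product, and that share barely moves up to 10.0 d, although the coupling partner was charged at 1.5 equiv.

| flask | solid substrate | coupling partner | remark | time |
|---|---|---|---|---|
| cedar | 0.027 M | 1.5 equiv (fed, over 2.0 h) | run made earlier |  |
| elm | 0.11 M | 1.5 equiv (fed, over 2.0 h) | run made earlier |  |
| flask | 0.054 M | 1.50 equiv (fed, over 2.0 h) |  | 15 d |

| run | time / d | side product / % | target / % |
|---|---|---|---|
| cedar | 0.833 | 0 | 4.3 |
| cedar | 2.50 | 7.3 | 1.7 |
| cedar | 4.00 | 12.4 | 0 |
| cedar | 6.00 | 12.5 | 1.2 |
| cedar | 10.0 | 12.3 | 0 |
| elm | 1.67 | 1.4 | 2.2 |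
| elm | 4.00 | 4.6 | 0 |
| elm | 5.00 | 3.2 | 0 |
| elm | 8.00 | 4.7 | 0 |
| elm | 10.0 | 5.6 | 0 |

(each reading ± 1 percentage point)

- the state of affairs at 15 d: stopped, and by what, or still going (for what has run out or reacted, a solid counts together with what of it has only dissolved) (the coupling partner has run out first / all of the solid substrate has reacted / it is still moving)
- the side product standing at 15 d, as a percentage of the solid substrate charged

- percentages count the solid substrate that a species holds: one side product counts as two
- target is meant together with its solid product
- solid, in amounts per volume of the solution: solid substrate, solid product
- steps thought possible: solid substrate <-> dissolved substrate; dissolved substrate + coupling partner -> target; dissolved substrate + target -> side product; solid product <-> target; coupling partner -> decomposed reagent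
- at the start none of the solid substrate is in solution
- what has only dissolved of solid substrate counts as not reacted
- the reaction counts as stopped when no species that holds the solid substrate changes by six tenths of a point or more over the second half of the time

So I take the coupling partner to be lost to decomposed reagent while solid substrate remains, and I reckon with a stopping amount: the mean plateau share of side product times the charge. Cedar gives 3.35 mM and elm 4.98 mM, so the larger charge holds more, but far from in proportion. If substrate enters solution at a steady rate and the coupling partner dies away first-order, each e-fold of charge buys a fixed extra time, and so a fixed extra amount. Between the runs the stopping amount gains 1.16 mM per e-fold of charge, and this stopping step is what I carry. The flask at 0.054 M lies 0.693 e-folds above cedar, so it should stop at 4.15 mM, or 7.69% of its charge.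

The weak link is the logarithmic form. A power law through the same two levels gives 7.54%, which moves my number by 0.15 percentage points, against a scatter of 1 point on one reading. I commit to 7.69%.

The forecast says the coupling partner has run out first, with 7.5% between 6.3% and 9%, a little below my figure, on the ground that “the reaction stops early because the coupling partner is lost”.

The flask gives 7.64%, and its state is: the coupling partner has run out first. By the charges the solid substrate is the limiting reagent, with 1.50 equiv of coupling partner against it, yet in the flask the coupling partner stands at 0% at 15.0 d, and the side product is still 7.64% at 150 d.

    solid substrate ⇌ dissolved substrate, rate k1*(cs1 - [dissolved substrate]) while solid is left; crystals form when [dissolved substrate] > cs1 (solubility = 1.10 mM, k = 9.84 × 10⁻⁴ min⁻¹)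
    dissolved substrate + coupling partner → target (k = 0.839 M⁻¹ min⁻¹)
    dissolved substrate + target → side product (k = 1.53 M⁻¹ min⁻¹)
    solid product ⇌ target, rate k4*(cs4 - [target]) while solid is left; crystals form when [target] > cs4 (solubility = 18.0 mM, k = 0.489 min⁻¹)
    coupling partner → decomposed reagent (k = 0.00153 min⁻¹)

The flask's stopping amount, 4.12 mM, lies 0.664 stopping steps above cedar, where its charge lies 0.693 e-folds above. For a neighbour flask at 0.022 M, below cedar, the same step gives 14.1%, and that neighbour stands at 14.1%.

(The numbers in the tables stem from a simulated flask for substances that don't exist; noise was put on by code.)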